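1. At 2.50 min the elm flask shows less D than the X it has used: 85.3% against 95.3%. I suppose that dissolved Z makes D and then also consumes it. So watch the shortfall, 10.0% in elm.

common to all: Z 0.016 mM (held)

| flask | X | remark | time |
|---|---|---|---|
| elm | 0.10 mM | run made earlier |  |
| alder | 0.40 mM | run made earlier |  |
| flask | 0.20 mM |  | 2.5 min |

| run | time / min | D / % | X / % |
|---|---|---|---|
| elm | 0.200 | 8.9 | 90.9 |
| elm | 0.500 | 24.9 | 76.0 |
| elm | 1.00 | 48.2 | 51.3 |
| elm | 2.50 | 85.3 | 4.7 |
| alder | 0.667 | 10.0 | 89.8 |
| alder | 1.33 | 19.2 | 79.7 |
| alder | 2.00 | 29.1 | 69.9 |
| alder | 2.50 | 36.4 | 62.6 |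

(scatter of a reading: 0.5 percentage points)

- at the start none of Z is in solution

- amount of D at 2.5 min, in percent of the X charged
- the change that raises the amount of D at 2.5 min, in percent of the X charged most ("none" if none brings more than 2 percentage points) (winter / dusk / none)
- amount of D at 2.5 min, in percent of the X charged, after dusk

2. Winter doubles the saturation concentration of Z, and dusk doubles its transfer coefficient.

3. I divide the rate of losing D by the rate of making it. If both steps are first order in dissolved Z, its concentration cancels, leaving s[D]/[X], with s the ratio of the two rate constants, and time drops out. For small s, with x the share of X left, the shortfall is s(−ln x − 1 + x). Elm gives the loss ratio s, the inverse of the selectivity factor, as 0.0475, a reading with its scatter.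

4. The charge: alder uses X at 0.0598 mM/min on average, and elm, up to 1.00 min, at 0.0487 mM/min. I take their mean for the flask, charged between them. That leaves x = 32.2%, a shortfall of 2.17% and D at 65.7%.

5. The supply: the flask holds twice the X of elm, so doubling the supply gives it about elm's supply per X, and I estimate elm's ending, 85.3% of D, a gain of 20 percentage points. On the rule, winter and dusk share one curve of shortfall against x, so it doesn't separate them.

6. The forecast says 64.5%, dusk and 83%, holding that “Dusk keeps Z lower while X remains”. I take its choice. My D values stand slightly higher.

7. The flask gives 65.0% of D, and 86.3% after dusk, which adds 21 points against 19 points for winter. L is dissolved Z and J is what D becomes.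

    Z ⇌ L, rate k1*(csat - [L]) (kL = 0.0650 /s)
    X + L → D (k = 4600 /M/s)
    L + D → J (k = 210 /M/s)

At 2.50 min the flask still holds 33.1% of X and 1.96% as J. The neighbour charged with 0.12 mM of X ends with 9.62% of X, so s puts its shortfall at 6.83%, and it holds 6.30% as J.

The data come from a simulation with made-up constants; scatter was added.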